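**Retrosynthetic overview**
- Target 38 ⇒ diol 35 by a final chemoselective angeloylation of the primary C15–OH; the C5 acetate is put on while O3 and O15 are tied up as an acetonide.
- The ten-membered carbocycle is closed last of the rings, at C9–C10, by intramolecular alkylation of an allylic sulfone anion with an allylic chloride, followed by reductive desulfonylation.
- C1=C2 and C15 come from an alkyne: directed trans-hydroalumination/iodination, then Pd carbonylation to a butenolide, which fixes C15 cis to C3 and differentiates O3 from O5.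
- C3 is set by a 1,3-anti directed reduction of a β-hydroxy ynone (Weinreb amide plus lithium acetylide); C4 and C5 are set in the key fragment union, an intermolecular Evans syn aldol forming C4–C5.
- Ring order: butenolide (temporary, step 11) → dioxepine acetonide (temporary, step 16) → ten-membered carbocycle (step 19).

Convention and assumption: locants C1–C10 and C15 are those of the target ring (C1 carries C15H2O, C2 is its alkene partner, C3 = CHOH, C4 = CH(i-Pr), C5 = CHOAc, C6, C7 = C(Me), C8 = alkene CH, C9, C10); compounds 1, 8, 9, 14 and 36 are taken as purchasable.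

**Route**

Step 1
Reactants: 1 tert-butyl(but-3-yn-1-yloxy)dimethylsilane
Product: 4 (E)-5-((tert-butyldimethylsilyl)oxy)-3-methylpent-2-en-1-ol, via alkenyldimethylalane 2 (not isolated), via lithium alkenylalanate 3 (not isolated)
Conditions: AlMe3 (2.5 eq), Cp2ZrCl2 (0.25 eq), CH2Cl2, 0 °C to rt; then n-BuLi, THF, −78 °C; (CH2O)n, −78 °C to rt; aq. work-up
Reagents that add atoms: trimethylaluminium C[Al](C)C; paraformaldehyde (formaldehyde unit) C=O
Why: Negishi Zr-catalysed carboalumination adds Me–Al syn with Al at the terminus, so hydroxymethylation of the ate complex with retention gives the (E)-trisubstituted alkene (C9 trans to C6).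

Step 2
Reactants: 4 (E)-5-((tert-butyldimethylsilyl)oxy)-3-methylpent-2-en-1-ol
Product: 5 (E)-tert-butyl((5-((4-methoxybenzyl)oxy)-3-methylpent-3-en-1-yl)oxy)dimethylsilane
Conditions: NaH, PMBCl, Bu4NI (cat.), THF/DMF, 0 °C to rt
Reagents that add atoms: 4-methoxybenzyl chloride COc1ccc(CCl)cc1
Why: Williamson etherification protects the allylic C9 oxygen as a PMB ether orthogonal to all later silyl groups.

Step 3
Reactants: 5 (E)-tert-butyl((5-((4-methoxybenzyl)oxy)-3-methylpent-3-en-1-yl)oxy)dimethylsilane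
Product: 6 (E)-5-((4-methoxybenzyl)oxy)-3-methylpent-3-en-1-ol
Conditions: TBAF, THF, 0 °C to rt
Reagents that add atoms: none
Why: Fluoride desilylation frees the homoallylic alcohol while the PMB ether is inert.

Step 4
Reactants: 6 (E)-5-((4-methoxybenzyl)oxy)-3-methylpent-3-en-1-ol
Product: 7 (E)-5-((4-methoxybenzyl)oxy)-3-methylpent-3-enal
Conditions: Dess–Martin periodinane, NaHCO3, CH2Cl2, 0 °C; short work-up, used at once
Reagents that add atoms: none
Why: Buffered Dess–Martin oxidation is neutral enough to give the β,γ-unsaturated aldehyde without migration of the alkene into conjugation.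

Step 5
Reactants: 8 (R)-4-benzyloxazolidin-2-one; 9 3-methylbutanoyl chloride
Product: 10 (R)-4-benzyl-3-(3-methylbutanoyl)oxazolidin-2-one
Conditions: n-BuLi, THF, −78 °C; then 9, −78 to 0 °C
Reagents that add atoms: none
Why: N-acylation of the lithiated oxazolidinone gives the Evans imide.

Step 6
Reactants: 10 (R)-4-benzyl-3-(3-methylbutanoyl)oxazolidin-2-one; 7 (E)-5-((4-methoxybenzyl)oxy)-3-methylpent-3-enal
Product: 12 (R)-4-benzyl-3-[(2R,3S,5E)-3-hydroxy-7-((4-methoxybenzyl)oxy)-5-methyl-2-(propan-2-yl)hept-5-enoyl]oxazolidin-2-one, via dibutylboron Z-enolate 11 (not isolated)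
Conditions: Bu2BOTf (1.2 eq), i-Pr2NEt (1.4 eq), CH2Cl2, 0 °C; then fresh 7, −78 to −10 °C; pH 7 buffer, MeOH, 30% H2O2, 0 °C
Reagents that add atoms: none
Why: Evans syn aldol: the Z-boron enolate reacts through a Zimmerman–Traxler chair on the face away from the benzyl group, which sets C4 and C5 (i-Pr and OH syn, absolute sense fixed by the (R)-auxiliary).

Step 7
Reactants: 12 Evans aldol adduct
Product: 13 (2R,3S,5E)-3-hydroxy-N-methoxy-7-((4-methoxybenzyl)oxy)-N,5-dimethyl-2-(propan-2-yl)hept-5-enamide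
Conditions: MeNHOMe·HCl, AlMe3, CH2Cl2, −20 to 0 °C; Rochelle salt work-up
Reagents that add atoms: N,O-dimethylhydroxylamine hydrochloride CNOC.Cl
Why: Weinreb transamination; the free β-hydroxyl (as aluminium alkoxide) directs attack to the exocyclic carbonyl, and the auxiliary is released without epimerisation.

Step 8
Reactants: 14 tert-butyldimethyl(prop-2-yn-1-yloxy)silane; 13 Weinreb amide
Product: 16 (5R,6S,8E)-1-((tert-butyldimethylsilyl)oxy)-6-hydroxy-10-((4-methoxybenzyl)oxy)-8-methyl-5-(propan-2-yl)dec-8-en-2-yn-4-one, via lithium acetylide 15 (not isolated)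
Conditions: 14 (3.5 eq), n-BuLi (3.3 eq), THF, −78 °C; then 13, −78 to −20 °C; aq. NH4Cl
Reagents that add atoms: none
Why: Weinreb ketone synthesis; one equivalent of acetylide deprotonates the hydroxyl and the chelated tetrahedral intermediate prevents over-addition, forming C2–C3.

Step 9
Reactants: 16 β-hydroxy ynone
Product: 17 (4R,5R,6S,8E)-1-((tert-butyldimethylsilyl)oxy)-10-((4-methoxybenzyl)oxy)-8-methyl-5-(propan-2-yl)dec-8-en-2-yne-4,6-diol
Conditions: Me4NBH(OAc)3, MeCN/AcOH 1:1, −30 °C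
Reagents that add atoms: none
Why: Evans–Saksena directed reduction; hydride is delivered intramolecularly from the C5 alkoxyborohydride through a chair transition state, giving the 1,3-anti diol and so setting C3.

Step 10
Reactants: 17 anti-diol alkyne
Product: 19 (2Z,4R,5R,6S,8E)-1-((tert-butyldimethylsilyl)oxy)-2-iodo-10-((4-methoxybenzyl)oxy)-8-methyl-5-(propan-2-yl)deca-2,8-diene-4,6-diol, via vinylalanate 18 (not isolated)
Conditions: Red-Al (4 eq), THF, 0 °C to rt; then I2, THF, −78 to 0 °C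
Reagents that add atoms: iodine II
Why: Hydroxyl-directed trans-hydroalumination of the propargylic alcohol puts H on C2 and Al on C1 (five-membered oxa-aluminacycle); iodinolysis with retention gives the vinyl iodide with I cis to C3 and C10 trans to C3.

Step 11
Reactants: 19 (Z)-vinyl iodide diol
Product: 20 (5S)-3-(((tert-butyldimethylsilyl)oxy)methyl)-5-[(3R,4S,6E)-4-hydroxy-8-((4-methoxybenzyl)oxy)-2,6-dimethyloct-6-en-3-yl]furan-2(5H)-one
Conditions: PdCl2(PPh3)2 (5 mol%), CO (1 atm), K2CO3, THF, 40 °C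
Reagents that add atoms: carbon monoxide [C-]#[O+]
Why: Pd-catalysed carbonylative lactonisation; the acyl-palladium is trapped by the cis C3–OH (five-membered ring strongly preferred over seven), which installs C15 cis to C3 and leaves O5 as the only free hydroxyl.

Step 12
Reactants: 20 hydroxy butenolide
Product: 21 butenolide 20 silylated at O5 (C5–OTBS; C3, C4, C5 unchanged)
Conditions: TBSOTf (1.2 eq), 2,6-lutidine, CH2Cl2, −78 °C, cold quench
Reagents that add atoms: tert-butyldimethylsilyl triflate CC(C)(C)[Si](C)(C)OS(=O)(=O)C(F)(F)F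
Why: Silylation of the hindered secondary alcohol is fast at −78 °C, where the butenolide is not converted into a silyloxyfuran.

Step 13
Reactants: 21 bis-silyl PMB butenolide
Product: 22 butenolide with free primary allylic C9–OH (C5–OTBS, C10–OTBS retained)
Conditions: DDQ, CH2Cl2/pH 7 buffer, 0 °C
Reagents that add atoms: none
Why: Oxidative PMB cleavage leaves silyl ethers, lactone and alkenes untouched.

Step 14
Reactants: 22 C9 allylic alcohol
Product: 24 butenolide carrying the C9 phenyl sulfone (PhSO2–C9H2–C8H=C7(Me)–), via allylic bromide 23 (not isolated)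
Conditions: CBr4, PPh3, CH2Cl2, −20 °C; then PhSO2Na, DMF, rt
Reagents that add atoms: sodium benzenesulfinate [Na+].[O-]S(=O)c1ccccc1
Why: Appel bromination followed by SN2 S-alkylation of sulfinate at the primary allylic carbon gives the sulfone with the (E)-alkene intact.

Step 15
Reactants: 24 sulfone butenolide
Product: 25 (E)-ene-1,4-diol (C3–OH and C15–OH free; C5–OTBS, C10–OTBS, C9–SO2Ph)
Conditions: DIBAL-H (4 eq), CH2Cl2, −78 to 0 °C; Rochelle salt
Reagents that add atoms: none
Why: Hydride reduction of the lactone through the lactol gives the diol, with the C1=C2 geometry (C15 cis to C3) inherited from the ring.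

Step 16
Reactants: 25 (E)-ene-1,4-diol
Product: 26 2,2-dimethyl-4,7-dihydro-1,3-dioxepine (acetonide across O3 and O15)
Conditions: 2,2-dimethoxypropane, PPTS (cat.), CH2Cl2, rt
Reagents that add atoms: 2,2-dimethoxypropane COC(C)(C)OC
Why: Acetalisation of the cis-ene-diol closes the seven-membered acetonide, a base- and fluoride-stable mask for O3 and O15.

Step 17
Reactants: 26 acetonide
Product: 27 acetonide with free primary allylic C10–OH
Conditions: TBAF (1.1 eq), AcOH (1.1 eq), THF, 0 °C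
Reagents that add atoms: none
Why: Selective desilylation: the unhindered primary allylic TBS ether cleaves while the hindered secondary C5–OTBS survives; buffering prevents base isomerisation of the allylic sulfone.

Step 18
Reactants: 27 C10 allylic alcohol
Product: 29 C10 allylic chloride, via allylic mesylate 28 (not isolated)
Conditions: MsCl, 2,4,6-collidine, LiCl, DMF, 0 °C
Reagents that add atoms: lithium chloride [Li+].[Cl-]
Why: Collington–Meyers chlorination; chloride displaces the mesylate by SN2 without allylic transposition, and collidine protects the acetonide.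

Step 19
Reactants: 29 sulfone allylic chloride
Product: 31 ten-membered macrocyclic sulfone (C9–C10 bond formed; C9 epimers), via lithiated sulfone 30 (not isolated)
Conditions: LiHMDS (1.5 eq), THF, slow addition of 29 to 2 mM final, −78 °C to rt
Reagents that add atoms: none
Why: Intramolecular SN2 alkylation of the α-sulfonyl allyl carbanion (α-attack) by the allylic chloride under high dilution closes the ring, with both (E)-trisubstituted alkenes already in place.

Step 20
Reactants: 31 macrocyclic sulfone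
Product: 32 desulfonylated macrocycle (C5–OTBS, O3/O15 acetonide)
Conditions: LiBHEt3, PdCl2(dppp) (5 mol%), THF, 0 °C
Reagents that add atoms: none
Why: Pd-catalysed reductive desulfonylation (Kotake–Inomata); hydride attacks the π-allyl at the less substituted C9 terminus, so C7=C8 stays in position and (E).

Step 21
Reactants: 32 silyl ether macrocycle
Product: 33 macrocycle with free C5–OH
Conditions: TBAF, THF, 45 °C
Reagents that add atoms: none
Why: Fluoride desilylation of the remaining silyl ether; the acetonide is inert.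

Step 22
Reactants: 33 C5 alcohol
Product: 34 C5 acetate
Conditions: Ac2O, pyridine, DMAP (cat.), CH2Cl2, rt
Reagents that add atoms: acetic anhydride CC(=O)OC(C)=O
Why: Acylation of the only free hydroxyl places the acetate on O5 unambiguously while O3 is masked.

Step 23
Reactants: 34 acetate acetonide
Product: 35 (1Z,7E)-diol: target skeleton with C5–OAc, C3–OH and C15–OH
Conditions: PPTS, MeOH, 0 °C to rt
Reagents that add atoms: none
Why: Mild acid transacetalisation removes the strained seven-membered acetonide without cleaving or migrating the acetate.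

Step 24
Reactants: 35 diol; 36 angelic acid ((Z)-2-methylbut-2-enoic acid)
Product: 38 target CNP0246594.1, via mixed anhydride 37 (not isolated)
Conditions: 36, 2,4,6-trichlorobenzoyl chloride, Et3N, toluene, rt; then 35, toluene, rt to 60 °C (no DMAP)
Reagents that add atoms: none
Why: Yamaguchi esterification without a nucleophilic catalyst acylates the primary allylic C15–OH in preference to the hindered secondary C3–OH and avoids Z-to-E isomerisation to the tiglate.

**Compound list**
1 | tert-butyl(but-3-yn-1-yloxy)dimethylsilane | C#CCCO[Si](C)(C)C(C)(C)C | starting material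
2 | (E)-[4-((tert-butyldimethylsilyl)oxy)-2-methylbut-1-en-1-yl]dimethylalane | C[Al](C)/C=C(\C)CCO[Si](C)(C)C(C)(C)C | intermediate (not isolated)
3 | lithium butyl[(E)-4-((tert-butyldimethylsilyl)oxy)-2-methylbut-1-en-1-yl]dimethylalanate | [Li+].CCCC[Al-](C)(C)/C=C(\C)CCO[Si](C)(C)C(C)(C)C | intermediate (not isolated)
4 | (E)-5-((tert-butyldimethylsilyl)oxy)-3-methylpent-2-en-1-ol | OC/C=C(\C)CCO[Si](C)(C)C(C)(C)C | intermediate
5 | (E)-tert-butyl((5-((4-methoxybenzyl)oxy)-3-methylpent-3-en-1-yl)oxy)dimethylsilane | COc1ccc(COC/C=C(\C)CCO[Si](C)(C)C(C)(C)C)cc1 | intermediate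
6 | (E)-5-((4-methoxybenzyl)oxy)-3-methylpent-3-en-1-ol | COc1ccc(COC/C=C(\C)CCO)cc1 | intermediate
7 | (E)-5-((4-methoxybenzyl)oxy)-3-methylpent-3-enal | COc1ccc(COC/C=C(\C)CC=O)cc1 | intermediate
8 | (R)-4-benzyloxazolidin-2-one | O=C1N[C@H](Cc2ccccc2)CO1 | starting material
9 | 3-methylbutanoyl chloride | CC(C)CC(Cl)=O | starting material
10 | (R)-4-benzyl-3-(3-methylbutanoyl)oxazolidin-2-one | CC(C)CC(=O)N1[C@H](Cc2ccccc2)COC1=O | intermediate
11 | (Z)-dibutylboron enolate of 10 | CCCCB(CCCC)O/C(=C\C(C)C)N1[C@H](Cc2ccccc2)COC1=O | intermediate (not isolated)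
12 | (R)-4-benzyl-3-[(2R,3S,5E)-3-hydroxy-7-((4-methoxybenzyl)oxy)-5-methyl-2-(propan-2-yl)hept-5-enoyl]oxazolidin-2-one | COc1ccc(COC/C=C(\C)C[C@H](O)[C@@H](C(C)C)C(=O)N2[C@H](Cc3ccccc3)COC2=O)cc1 | intermediate
13 | (2R,3S,5E)-3-hydroxy-N-methoxy-7-((4-methoxybenzyl)oxy)-N,5-dimethyl-2-(propan-2-yl)hept-5-enamide | COc1ccc(COC/C=C(\C)C[C@H](O)[C@@H](C(C)C)C(=O)N(C)OC)cc1 | intermediate
14 | tert-butyldimethyl(prop-2-yn-1-yloxy)silane | C#CCO[Si](C)(C)C(C)(C)C | starting material
15 | lithium acetylide of 14 | [Li]C#CCO[Si](C)(C)C(C)(C)C | intermediate (not isolated)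
16 | (5R,6S,8E)-1-((tert-butyldimethylsilyl)oxy)-6-hydroxy-10-((4-methoxybenzyl)oxy)-8-methyl-5-(propan-2-yl)dec-8-en-2-yn-4-one | COc1ccc(COC/C=C(\C)C[C@H](O)[C@@H](C(C)C)C(=O)C#CCO[Si](C)(C)C(C)(C)C)cc1 | intermediate
17 | (4R,5R,6S,8E)-1-((tert-butyldimethylsilyl)oxy)-10-((4-methoxybenzyl)oxy)-8-methyl-5-(propan-2-yl)dec-8-en-2-yne-4,6-diol | COc1ccc(COC/C=C(\C)C[C@H](O)[C@@H](C(C)C)[C@@H](O)C#CCO[Si](C)(C)C(C)(C)C)cc1 | intermediate
18 | sodium bis(2-methoxyethoxy) oxa-aluminacyclopentene from 17 (Al on C1 and O3, H on C2; O5 drawn as OH) | [Na+].COCCO[Al-]1(OCCOC)O[C@H]([C@H](C(C)C)[C@@H](O)C/C(C)=C/COCc2ccc(OC)cc2)C=C1CO[Si](C)(C)C(C)(C)C | intermediate (not isolated)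
19 | (2Z,4R,5R,6S,8E)-1-((tert-butyldimethylsilyl)oxy)-2-iodo-10-((4-methoxybenzyl)oxy)-8-methyl-5-(propan-2-yl)deca-2,8-diene-4,6-diol | COc1ccc(COC/C=C(\C)C[C@H](O)[C@@H](C(C)C)[C@@H](O)/C=C(\I)CO[Si](C)(C)C(C)(C)C)cc1 | intermediate
20 | (5S)-3-(((tert-butyldimethylsilyl)oxy)methyl)-5-[(3R,4S,6E)-4-hydroxy-8-((4-methoxybenzyl)oxy)-2,6-dimethyloct-6-en-3-yl]furan-2(5H)-one | COc1ccc(COC/C=C(\C)C[C@H](O)[C@@H](C(C)C)[C@H]2OC(=O)C(CO[Si](C)(C)C(C)(C)C)=C2)cc1 | intermediate
21 | butenolide 20 with C5–OTBS | COc1ccc(COC/C=C(\C)C[C@H](O[Si](C)(C)C(C)(C)C)[C@@H](C(C)C)[C@H]2OC(=O)C(CO[Si](C)(C)C(C)(C)C)=C2)cc1 | intermediate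
22 | butenolide with free C9–OH (C5–OTBS, C10–OTBS) | OC/C=C(\C)C[C@H](O[Si](C)(C)C(C)(C)C)[C@@H](C(C)C)[C@H]1OC(=O)C(CO[Si](C)(C)C(C)(C)C)=C1 | intermediate
23 | C9 allylic bromide of 22 | BrC/C=C(\C)C[C@H](O[Si](C)(C)C(C)(C)C)[C@@H](C(C)C)[C@H]1OC(=O)C(CO[Si](C)(C)C(C)(C)C)=C1 | intermediate (not isolated)
24 | C9 phenyl sulfone butenolide | O=S(=O)(C/C=C(\C)C[C@H](O[Si](C)(C)C(C)(C)C)[C@@H](C(C)C)[C@H]1OC(=O)C(CO[Si](C)(C)C(C)(C)C)=C1)c1ccccc1 | intermediate
25 | (E)-ene-1,4-diol: C3–OH, C15–OH, C10–OTBS, C5–OTBS, C9–SO2Ph | O=S(=O)(C/C=C(\C)C[C@H](O[Si](C)(C)C(C)(C)C)[C@@H](C(C)C)[C@@H](O)/C=C(\CO)CO[Si](C)(C)C(C)(C)C)c1ccccc1 | intermediate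
26 | O3/O15 acetonide (2,2-dimethyl-4,7-dihydro-1,3-dioxepine; C15 cis to C3 in the ring) with C10–OTBS | O=S(=O)(C/C=C(\C)C[C@H](O[Si](C)(C)C(C)(C)C)[C@@H](C(C)C)[C@H]1OC(C)(C)OCC(CO[Si](C)(C)C(C)(C)C)=C1)c1ccccc1 | intermediate
27 | acetonide with free C10–OH | O=S(=O)(C/C=C(\C)C[C@H](O[Si](C)(C)C(C)(C)C)[C@@H](C(C)C)[C@H]1OC(C)(C)OCC(CO)=C1)c1ccccc1 | intermediate
28 | C10 mesylate of 27 | O=S(=O)(C/C=C(\C)C[C@H](O[Si](C)(C)C(C)(C)C)[C@@H](C(C)C)[C@H]1OC(C)(C)OCC(COS(C)(=O)=O)=C1)c1ccccc1 | intermediate (not isolated)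
29 | C10 allylic chloride | O=S(=O)(C/C=C(\C)C[C@H](O[Si](C)(C)C(C)(C)C)[C@@H](C(C)C)[C@H]1OC(C)(C)OCC(CCl)=C1)c1ccccc1 | intermediate
30 | C9-lithiated sulfone of 29 | [Li+].O=S(=O)([CH-]/C=C(\C)C[C@H](O[Si](C)(C)C(C)(C)C)[C@@H](C(C)C)[C@H]1OC(C)(C)OCC(CCl)=C1)c1ccccc1 | intermediate (not isolated)
31 | macrocyclic C9 sulfone (ten-membered ring fused to the dioxepine, 7E, C5–OTBS) | C1C(S(=O)(=O)c3ccccc3)/C=C(\C)C[C@H](O[Si](C)(C)C(C)(C)C)[C@@H](C(C)C)[C@H]2OC(C)(C)OCC1=C2 | intermediate
32 | desulfonylated macrocycle (C5–OTBS, acetonide) | C1C/C=C(\C)C[C@H](O[Si](C)(C)C(C)(C)C)[C@@H](C(C)C)[C@H]2OC(C)(C)OCC1=C2 | intermediate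
33 | macrocycle with C5–OH | C1C/C=C(\C)C[C@H](O)[C@@H](C(C)C)[C@H]2OC(C)(C)OCC1=C2 | intermediate
34 | macrocycle with C5–OAc | C1C/C=C(\C)C[C@H](OC(C)=O)[C@@H](C(C)C)[C@H]2OC(C)(C)OCC1=C2 | intermediate
35 | de-angeloyl target: C5–OAc, C3–OH, C15–OH | OC/C1=C\[C@H](O)[C@H](C(C)C)[C@@H](OC(C)=O)C/C(C)=C/CC1 | intermediate
36 | angelic acid, (Z)-2-methylbut-2-enoic acid | C/C=C(/C)C(=O)O | starting material
37 | angelic 2,4,6-trichlorobenzoic mixed anhydride | C/C=C(/C)C(=O)OC(=O)c1c(Cl)cc(Cl)cc1Cl | intermediate (not isolated)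
38 | CNP0246594.1 | C/C=C(/C)C(=O)OC/C1=C\[C@H](O)[C@H](C(C)C)[C@@H](OC(C)=O)C/C(C)=C/CC1 | target

**Totals**
Total step count: 24. Longest linear sequence: 23 steps (steps 1–4 and 6–24, from 1 to 38); step 5 is a one-step side branch.

**Three steps most likely to fail, with fallbacks**

Step 6 (aldol). Aldehyde 7 is β,γ-unsaturated and can slip into conjugation, and the isovaleryl enolate is hindered. The fallback sets out from 7 (with 9) and comes back at 13. (R)-4-Benzylthiazolidine-2-thione F1 is N-acylated with 9 (Et3N, DMAP, CH2Cl2) to give the N-isovaleryl thiazolidinethione F2. Its chlorotitanium enolate (TiCl4, i-Pr2NEt, N-methylpyrrolidinone, CH2Cl2, −78 °C) adds to 7 at low temperature to give the Evans-syn thiazolidinethione aldol adduct F3 with the same C4/C5 configuration. The auxiliary is then displaced directly by MeNHOMe·HCl/imidazole at rt to give 13, which replaces steps 5–7 and also avoids the aluminium-mediated transamination of a hindered imide.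

Step 10 (hydroalumination–iodination). The vinyl aluminate carries a β-silyloxy group (C10–OTBS) and could eliminate to an allene. The fallback sets out from 17 and comes back at 19. Ru-catalysed trans-hydrosilylation ([Cp*Ru(MeCN)3]PF6, benzyldimethylsilane, CH2Cl2, 0 °C to rt) places silicon on C1, distal to the C3 hydroxyl, and gives the (Z)-vinylsilane F4, in which no metal–carbon bond is available for β-elimination. Iododesilylation with retention (NIS, 2,6-lutidine, hexafluoroisopropanol, 0 °C) then gives 19.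

Step 19 (macrocyclisation), together with the desulfonylation that follows it. The fallback sets out from 21 and comes back at 32, replacing steps 13–20 by a nickel(0) allyl–allyl coupling. DIBAL-H reduction of 21 gives the PMB ene-diol F5, and 2,2-dimethoxypropane/PPTS gives the PMB acetonide F6. DDQ frees the C9 alcohol to give the allylic alcohol F7, and buffered TBAF removes the primary silyl group to give the C9,C10-diol F8. CBr4/PPh3 gives the bis(allylic bromide) F9. Ni(cod)2 in DMF at 50 °C under high dilution couples the two primary allyl termini (C9–C10) to give 32 directly; the dioxepine ring holds the C1=C2 geometry during the π-allyl stage.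

**Further compounds**
F1 | step 6 | (R)-4-benzylthiazolidine-2-thione | S=C1N[C@H](Cc2ccccc2)CS1
F2 | step 6 | (R)-1-(4-benzyl-2-thioxothiazolidin-3-yl)-3-methylbutan-1-one | CC(C)CC(=O)N1[C@H](Cc2ccccc2)CSC1=S
F3 | step 6 | thiazolidinethione aldol adduct, (2R,3S,5E)-acyl chain as in 12 | COc1ccc(COC/C=C(\C)C[C@H](O)[C@@H](C(C)C)C(=O)N2[C@H](Cc3ccccc3)CSC2=S)cc1
F4 | step 10 | (Z)-vinylsilane: 19 with benzyldimethylsilyl in place of iodine | COc1ccc(COC/C=C(\C)C[C@H](O)[C@@H](C(C)C)[C@@H](O)/C=C(\[Si](C)(C)Cc2ccccc2)CO[Si](C)(C)C(C)(C)C)cc1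
F5 | step 19 | PMB ene-diol from 21 (C3–OH, C15–OH, C9–OPMB, C10–OTBS, C5–OTBS) | COc1ccc(COC/C=C(\C)C[C@H](O[Si](C)(C)C(C)(C)C)[C@@H](C(C)C)[C@@H](O)/C=C(\CO)CO[Si](C)(C)C(C)(C)C)cc1
F6 | step 19 | PMB acetonide (O3/O15 dioxepine) | COc1ccc(COC/C=C(\C)C[C@H](O[Si](C)(C)C(C)(C)C)[C@@H](C(C)C)[C@H]2OC(C)(C)OCC(CO[Si](C)(C)C(C)(C)C)=C2)cc1
F7 | step 19 | acetonide with free C9–OH and C10–OTBS | OC/C=C(\C)C[C@H](O[Si](C)(C)C(C)(C)C)[C@@H](C(C)C)[C@H]1OC(C)(C)OCC(CO[Si](C)(C)C(C)(C)C)=C1
F8 | step 19 | acetonide C9,C10-diol | OC/C=C(\C)C[C@H](O[Si](C)(C)C(C)(C)C)[C@@H](C(C)C)[C@H]1OC(C)(C)OCC(CO)=C1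
F9 | step 19 | acetonide bis(allylic bromide) | BrC/C=C(\C)C[C@H](O[Si](C)(C)C(C)(C)C)[C@@H](C(C)C)[C@H]1OC(C)(C)OCC(CBr)=C1
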